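# Proposed synthesis of (1R,2S,3S,4S)-4-bromo-2-[(3S)-3-hydroxy-3-methylpent-4-en-1-yl]-1,3-dimethyl-3-(4-methylpent-3-en-1-yl)cyclohexan-1-ol (23)

Atom labels used throughout: ring C1 (CH carrying the side chain), C2 (quaternary), C3 (CHBr), C4, C5 (CH2), C6 (C(CH3)OH). Side chain on C1: C7, C8 (CH2), C9 (carbinol), C10=C11 (vinyl). Chain on C2: C1′, C2′ (CH2), C3′=C4′(CH3)2.

## Analysis of the target

Compound 23 is a single cyclohexane ring substituted on four contiguous atoms: C6 is a tertiary carbinol, C1 a methine carrying the side chain C7–C11 with the tertiary allylic carbinol C9, C2 a quaternary carbon with a methyl group and the 4-methylpent-3-enyl chain, and C3 a secondary bromide. Four of the five stereocentres are in the ring (1S, 2S, 3S, 6R in these labels): bromine is cis to the C2 methyl and trans to the C2 chain, the C1 side chain is cis to the C2 methyl, and the C6 hydroxyl is cis to the C1 side chain. In the favoured chair the bromine, both chains and the C6 methyl are equatorial, while the C2 methyl and the C6 hydroxyl are axial on the same face. The fifth stereocentre, C9 (S), is two methylenes away from the ring and cannot be controlled from it. The bromide sits next to a quaternary carbon, so it cannot be made by substitution, and it can be lost by elimination or by 1,3-displacement from a C1 enolate. The two tertiary alcohols (one allylic) ionise in acid, and the trisubstituted alkene is attacked by electrophiles and boranes. The difficulty is therefore the quaternary centre C2 flanked by two stereocentres, one of them a C–Br bond of fixed configuration, plus a remote carbinol that needs its own source of chirality. The strategy rests on the C2–C3 pair: a carbon substituent (C1′) and a bromine, anti on adjacent ring atoms with C1 next door, is the pattern left when Br+ and a carbon migrating from C1 add anti across a C2=C3 double bond.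

## Retrosynthetic reasoning

**C10=C11.** The vinyl group of 23 is cut last, back to hydroxy aldehyde 22, triol 21 and acetonide 20. A terminal alkene would not survive the hydroboration that puts oxygen on C6, so it must come after it. Carrying C9 as a protected 1,2-diol means its configuration is brought in, not made late. An addition of a vinyl nucleophile to a C9 methyl ketone was set aside: the ring gives no bias at that distance, and a catalyst would have to tell a methyl from an unbranched alkyl group. The forward steps must oxidise one primary alcohol beside two tertiary ones and methylenate an aldehyde whose α-carbon is quaternary and so configurationally safe.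

**C3′=C4′.** The trisubstituted alkene of 20 is cut to aldehyde 19 and its dioxolane 18. Both the bromination and the hydroboration would attack this alkene, so the chain travels as a masked aldehyde. A Wittig reaction completes it without creating a stereocentre. The forward step must open the aldehyde acetal while the acetonide stays.

**C6–CH3.** Removing the methyl group from 18 gives ketone 17. In its chair the axial C2 methyl blocks one face, so a methyl nucleophile should enter equatorially and give the axial hydroxyl cis to the C2 methyl. The addition must avoid enolisation toward C1, because a C1 enolate could displace the C3 bromide.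

**C6–O and C1–H.** Ketone 17 comes from alcohol 16, and 16 from alkene 14 (C1=C6) by hydroboration. Boron goes to the less substituted C6 and hydrogen to C1 on the same face, which sets C1. The alkene is placed here because the key step leaves a ketone at C1 with only one enolisable neighbour.

**C1–C7.** Alkene 14 is cut between sp2 C1 and C7 into enol triflate 8 and iodide 12, joined through alkylzinc iodide 13. Triflate 8 forms from ketone 6 with no regiochemical choice, since C2 is quaternary. Iodide 12 carries C9 from the chiral pool: it comes through alcohol 11 and triol 10 from acid 9. The carboxyl group next to the carbinol becomes C10 and the distant one C7, so the (S) descriptor is kept throughout.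

**C2–C1′ and C3–Br (key).** Bromoketone 6 is cut back to tertiary allylic alcohol 5. In the forward direction a bromonium ion on C2=C3 is opened at C2 by the chain migrating from C1 as the carbinol becomes the ketone. One step forms two bonds and both stereocentres, stereospecifically from the single stereocentre of 5, and leaves the ketone needed for the next disconnection. No other cut makes the C–Br bond directly in its final configuration.

**C1–C1′.** Alcohol 5 is cut into enone 4 and dialkylzinc 3, made from bromide 1. A catalytic enantioselective 1,2-addition sets the only stereocentre the ring needs; everything else in the ring is relayed from it.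

## Alternatives that were turned down

**Alternative 1:** The ring is cut at C3–C4 and C1–C6, with a nitro group in place of bromine and a formyl group in place of the side chain.
- Forward key step: under amine catalysis the nitronate carbon of nitroaldehyde A1 adds to enone A2, and the enamine of the aldehyde closes onto the methyl ketone to give β-hydroxy aldehyde A3.
- For: the ring and C1, C3 and C6 form in one operation from acyclic material that already holds C2 and the intact 4-methylpent-3-enyl chain. The C6 carbinol arrives with its methyl group. On ring-forming economy and on C6 this is stronger than the chosen route, which needs three steps for C6 and a Wittig reaction for the chain.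
- Against: C3 carries nitrogen. There is no stereospecific exchange of a secondary nitro group for bromine next to a quaternary carbon; the detour runs through a Nef reaction, reduction and substitution with inversion at a neopentyl-type carbon, where rearrangement and elimination are likely. The nitronate carbon is itself neopentyl, the aldol closure onto a ketone is reversible, and the formyl group must still be extended by four carbons including C9.
- Comparison: more steps are added after the key step than are saved before it. The chosen strategy forms the C–Br bond and C2 together in their final configuration.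

**Alternative 2:** The cuts are C1–C7 and C2–C1′, both chains being attached to a ring that already has the C6 carbinol.
- Forward key step: the magnesium alkoxide of hydroxy enone A4 guides Grignard reagent A5 to C1 on the oxygen face, and the C2 enolate is alkylated by iodide A6 on the opposite face, giving ketone A7.
- For: it is the most convergent plan. C1 and C2 are set in one flask relative to C6, the 4-methylpent-3-enyl chain enters intact, and the carbon skeleton is reached in fewer steps than in the chosen route.
- Against: C3 is a ketone in A7. The bromide would have to come from the axial alcohol by substitution with inversion at a secondary carbon flanked by quaternary C2, where SN2 is very slow and ionisation invites migration of a C2 substituent. Alkylation of a tetrasubstituted magnesium enolate by an unactivated homoallylic iodide is slow and competes with elimination. A4 needs its own asymmetric access, and C9 is still left to an unbiased addition to a methyl ketone.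
- Comparison: the step economy is better up to A7, but the hardest bond of the target remains unmade. The chosen strategy gives a longer but direct path to that bond.

**Alternative 3:** The cuts are C1–C2 and C3–C4, a [4+2] disconnection.
- Forward key step: nitroalkene A8 adds endo to silyloxydiene A9, which carries the complete silyl-protected side chain, and hydrolysis of the silyl enol ether gives nitro ketone A10.
- For: the ring and C1, C2 and C3 form in one step, with relative configuration following from the alkene geometries and the endo rule. The side chain arrives finished and the C6 ketone is in place. It is stronger on convergence; the chosen route needs three steps after the coupling to finish the vinyl carbinol.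
- Against: a β,β-disubstituted nitroalkene must form the quaternary centre in the bond to the substituted diene terminus, the least favourable combination, so a stepwise Michael pathway with loss of geometry is likely. C9 is too remote to select a diene face, so a chiral catalyst is needed or diastereomers result. C1 ends α to the ketone, and the nitro-to-bromide problem of alternative 1 returns. Two alkenes carried throughout restrict later reagents.
- Comparison: the chosen route is more linear, but its absolute configuration comes from one catalytic step and one chiral-pool acid, and the bromide is never made by substitution.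

Key step: step 3

## Route

Assumption: the antipode of the bis(sulfonamide) diol ligand (from trans-cyclohexane-1,2-diamine and camphor-10-sulfonyl chloride, carbonyl groups reduced to the exo alcohols) that leads to (S)-5 is used; the sense of induction would be checked on the first batch, and the other antipode is equally accessible.

Assumption: (S)-citramalic acid 9 is taken as a commercial chiral-pool acid.

Step 1
Reactants: 1 2-(2-bromoethyl)-1,3-dioxolane
Product: 3 bis[2-(1,3-dioxolan-2-yl)ethyl]zinc, via Grignard reagent 2 (not isolated)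
Conditions: Mg, THF, 25–30 °C; then Zn(OMe)2 (0.5 equiv), NaOMe (1 equiv), Et2O, 0 °C to rt; centrifugation, solution titrated
Reagents that add atoms: zinc methoxide, CO[Zn]OC
Why: Grignard formation from this β-acetal bromide is reliable below 30 °C, and transmetallation with zinc methoxide precipitates magnesium as its methoxide, giving a salt-free dialkylzinc; halide salts would open a racemic pathway in step 2.

Step 2
Reactants: 4 2-methylcyclohex-2-en-1-one; 3 bis[2-(1,3-dioxolan-2-yl)ethyl]zinc
Product: 5 (1S)-1-[2-(1,3-dioxolan-2-yl)ethyl]-2-methylcyclohex-2-en-1-ol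
Conditions: bis(sulfonamide) diol ligand (10 mol %), Ti(OiPr)4 (1.2 equiv), 3 (2 equiv), toluene/hexane, rt; aq NH4Cl
Reagents that add atoms: none
Why: Titanium/bis(sulfonamide) diol-catalysed enantioselective 1,2-addition of a dialkylzinc to a ketone; α-substituted cyclic enones suit it because the two flanks of the carbonyl (trisubstituted sp2 carbon against CH2) differ strongly, and the catalyst sets C1 as (S).

Step 3
Reactants: 5 (1S)-1-[2-(1,3-dioxolan-2-yl)ethyl]-2-methylcyclohex-2-en-1-ol
Product: 6 (2S,3S)-3-bromo-2-[2-(1,3-dioxolan-2-yl)ethyl]-2-methylcyclohexan-1-one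
Conditions: NBS (1.1 equiv), NaHCO3, CH2Cl2, −40 to 0 °C, dark
Reagents that add atoms: N-bromosuccinimide, O=C1CCC(=O)N1Br
Why: The reagent transfers Br+ to C2=C3 on the face of the C1 hydroxyl (hydrogen bond to the reagent or a transient hypobromite), and the bromonium ion is opened at its tertiary end C2 from the opposite face by the C1–C1′ bond while the hydroxyl oxygen becomes the carbonyl, so C3–Br and C2–C1′ form in one anti addition. The closest known reaction type is the halonium-induced semipinacol rearrangement of tertiary allylic alcohols to α-quaternary β-halo ketones. No ring is closed. C2 (S) is set by suprafacial transfer of the chain from C1, whose stereocentre is consumed, and C3 (S) by the face of bromination, which must be anti to the migrating bond. The step needs facial selectivity, migration of the chain in preference to the C1–C6 ring bond or to closure by oxygen, and chemoselectivity against the acetal. A(1,2) strain to the C2 methyl holds the chain pseudoaxial and antiperiplanar to the breaking C2–Br bond, the C1–C6 bond lies near the alkene plane, and a hydroxyl syn to bromine cannot close an epoxide. The product cannot lose HBr toward the carbonyl because C2 has no hydrogen; bicarbonate and darkness protect the acetal from HBr and from radical bromination.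

Step 4
Reactants: 6 (2S,3S)-3-bromo-2-[2-(1,3-dioxolan-2-yl)ethyl]-2-methylcyclohexan-1-one
Product: 8 (5S,6S)-5-bromo-6-[2-(1,3-dioxolan-2-yl)ethyl]-6-methylcyclohex-1-en-1-yl trifluoromethanesulfonate, via potassium enolate 7 (not isolated)
Conditions: KN(SiMe3)2 (1.1 equiv), THF, −78 °C; PhNTf2, −78 to 0 °C
Reagents that add atoms: N-phenylbis(trifluoromethanesulfonimide), O=S(=O)(N(c1ccccc1)S(=O)(=O)C(F)(F)F)C(F)(F)F
Why: Enolate O-triflation; only C6 carries α-hydrogens, so the enolate is regiodefined, and at −78 °C ketone deprotonation is much faster than E2 loss of HBr from the hindered secondary bromide.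

Step 5
Reactants: 9 (2S)-2-hydroxy-2-methylbutanedioic acid ((S)-citramalic acid)
Product: 10 (2S)-2-methylbutane-1,2,4-triol
Conditions: BH3·SMe2, B(OMe)3, THF, 0 °C to rt; MeOH
Reagents that add atoms: none
Why: Borane reduces both carboxylic acids to primary alcohols; the stereocentre is quaternary and untouched.

Step 6
Reactants: 10 (2S)-2-methylbutane-1,2,4-triol
Product: 11 2-[(4S)-2,2,4-trimethyl-1,3-dioxolan-4-yl]ethan-1-ol
Conditions: Me2C(OMe)2, acetone, TsOH·H2O (cat.), rt; Et3N
Reagents that add atoms: 2,2-dimethoxypropane, COC(C)(C)OC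
Why: Acetonide formation under thermodynamic control favours the five-membered dioxolane across the 1,2-diol over the six-membered dioxane, leaving the C4 hydroxyl free.

Step 7
Reactants: 11 2-[(4S)-2,2,4-trimethyl-1,3-dioxolan-4-yl]ethan-1-ol
Product: 12 (4S)-4-(2-iodoethyl)-2,2,4-trimethyl-1,3-dioxolane
Conditions: I2, PPh3, imidazole, CH2Cl2, 0 °C to rt
Reagents that add atoms: iodine, II
Why: Appel-type iodination of a primary alcohol; imidazole buffers the medium so that the acetonide survives.

Step 8
Reactants: 12 (4S)-4-(2-iodoethyl)-2,2,4-trimethyl-1,3-dioxolane; 8 (5S,6S)-5-bromo-6-[2-(1,3-dioxolan-2-yl)ethyl]-6-methylcyclohex-1-en-1-yl trifluoromethanesulfonate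
Product: 14 (4S)-4-(2-{(5S,6S)-5-bromo-6-[2-(1,3-dioxolan-2-yl)ethyl]-6-methylcyclohex-1-en-1-yl}ethyl)-2,2,4-trimethyl-1,3-dioxolane, via alkylzinc iodide 13 (not isolated)
Conditions: 12, Zn dust (activated: BrCH2CH2Br, Me3SiCl), LiCl, THF, 35 °C, decanted from Zn; then 8, Pd(PPh3)4 (5 mol %), THF, 55 °C
Reagents that add atoms: none
Why: Negishi sp2–sp3 coupling; zerovalent palladium inserts into the alkenyl C–OTf bond far faster than into the hindered secondary C–Br bond, the alkylzinc tolerates both acetals, and its oxygen is on the γ-carbon so β-elimination is not possible.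

Step 9
Reactants: 14 (4S)-4-(2-{(5S,6S)-5-bromo-6-[2-(1,3-dioxolan-2-yl)ethyl]-6-methylcyclohex-1-en-1-yl}ethyl)-2,2,4-trimethyl-1,3-dioxolane
Product: 16 (1S,2S,3S,4S)-4-bromo-3-[2-(1,3-dioxolan-2-yl)ethyl]-3-methyl-2-{2-[(4S)-2,2,4-trimethyl-1,3-dioxolan-4-yl]ethyl}cyclohexan-1-ol, via alkylborane 15 (not isolated)
Conditions: BH3·THF, THF, 0 °C to rt; NaOH, H2O2, H2O, 0 °C
Reagents that add atoms: hydrogen peroxide, OO
Why: Hydroboration–oxidation; boron adds to the less substituted C6 and hydrogen to C1 on the same face, and the borane should approach opposite the pseudoaxial C2 methyl and the C3 bromine, so that the side chain ends cis to the C2 methyl (C1 S); oxidation proceeds with retention.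

Step 10
Reactants: 16 (1S,2S,3S,4S)-4-bromo-3-[2-(1,3-dioxolan-2-yl)ethyl]-3-methyl-2-{2-[(4S)-2,2,4-trimethyl-1,3-dioxolan-4-yl]ethyl}cyclohexan-1-ol
Product: 17 (2S,3S,4S)-4-bromo-3-[2-(1,3-dioxolan-2-yl)ethyl]-3-methyl-2-{2-[(4S)-2,2,4-trimethyl-1,3-dioxolan-4-yl]ethyl}cyclohexan-1-one
Conditions: Dess–Martin periodinane, NaHCO3, CH2Cl2, 0 °C to rt
Reagents that add atoms: none
Why: Dess–Martin oxidation under buffered, non-basic conditions gives the C6 ketone without epimerising C1 or forming an enolate next to the γ-bromide.

Step 11
Reactants: 17 (2S,3S,4S)-4-bromo-3-[2-(1,3-dioxolan-2-yl)ethyl]-3-methyl-2-{2-[(4S)-2,2,4-trimethyl-1,3-dioxolan-4-yl]ethyl}cyclohexan-1-one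
Product: 18 (1R,2S,3S,4S)-4-bromo-3-[2-(1,3-dioxolan-2-yl)ethyl]-1,3-dimethyl-2-{2-[(4S)-2,2,4-trimethyl-1,3-dioxolan-4-yl]ethyl}cyclohexan-1-ol
Conditions: MeLi, CeCl3 (anhydrous), THF, −78 °C; aq NH4Cl
Reagents that add atoms: methyllithium, [Li]C
Why: Organocerium 1,2-addition to a hindered, enolisable ketone with little basicity; in the chair with equatorial side chain and bromine the axial C2 methyl blocks axial attack, so the methyl group enters equatorially and the hydroxyl becomes axial, cis to the C2 methyl (C6 R).

Step 12
Reactants: 18 (1R,2S,3S,4S)-4-bromo-3-[2-(1,3-dioxolan-2-yl)ethyl]-1,3-dimethyl-2-{2-[(4S)-2,2,4-trimethyl-1,3-dioxolan-4-yl]ethyl}cyclohexan-1-ol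
Product: 19 3-[(1S,2S,3R,6S)-6-bromo-3-hydroxy-1,3-dimethyl-2-{2-[(4S)-2,2,4-trimethyl-1,3-dioxolan-4-yl]ethyl}cyclohexyl]propanal
Conditions: PPTS (cat.), acetone (2 % H2O), 50 °C
Reagents that add atoms: water, O
Why: Acid-catalysed acetal exchange with the solvent frees the aldehyde, while the acetonide, itself an acetone ketal, is held by mass action; partial loss of the acetonide would be harmless, since the diol is the substrate of step 15.

Step 13
Reactants: 19 3-[(1S,2S,3R,6S)-6-bromo-3-hydroxy-1,3-dimethyl-2-{2-[(4S)-2,2,4-trimethyl-1,3-dioxolan-4-yl]ethyl}cyclohexyl]propanal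
Product: 20 (1R,2S,3S,4S)-4-bromo-1,3-dimethyl-3-(4-methylpent-3-en-1-yl)-2-{2-[(4S)-2,2,4-trimethyl-1,3-dioxolan-4-yl]ethyl}cyclohexan-1-ol
Conditions: iPrPPh3I, n-BuLi (2.5 equiv of ylide), THF, 0 °C; then 19, −78 to 0 °C
Reagents that add atoms: isopropyltriphenylphosphonium iodide, CC(C)[P+](c1ccccc1)(c1ccccc1)c1ccccc1.[I-]
Why: Wittig olefination of an unhindered aldehyde with a non-stabilised ylide; one extra equivalent covers the tertiary hydroxyl, and the trisubstituted alkene has no geometry to control.

Step 14
Reactants: 20 (1R,2S,3S,4S)-4-bromo-1,3-dimethyl-3-(4-methylpent-3-en-1-yl)-2-{2-[(4S)-2,2,4-trimethyl-1,3-dioxolan-4-yl]ethyl}cyclohexan-1-ol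
Product: 21 (2S)-4-[(1S,2S,3S,6R)-3-bromo-6-hydroxy-2,6-dimethyl-2-(4-methylpent-3-en-1-yl)cyclohexyl]-2-methylbutane-1,2-diol
Conditions: AcOH/H2O (4:1), 40 °C
Reagents that add atoms: none
Why: Mild aqueous acid hydrolyses the acetonide; these conditions are too weak to protonate the trisubstituted alkene or ionise the saturated tertiary alcohols.

Step 15
Reactants: 21 (2S)-4-[(1S,2S,3S,6R)-3-bromo-6-hydroxy-2,6-dimethyl-2-(4-methylpent-3-en-1-yl)cyclohexyl]-2-methylbutane-1,2-diol
Product: 22 (2S)-4-[(1S,2S,3S,6R)-3-bromo-6-hydroxy-2,6-dimethyl-2-(4-methylpent-3-en-1-yl)cyclohexyl]-2-hydroxy-2-methylbutanal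
Conditions: SO3·pyridine, DMSO, Et3N, CH2Cl2, 0 °C
Reagents that add atoms: none
Why: Parikh–Doering oxidation; only the primary alcohol can be oxidised, activated DMSO does not cleave the 1,2-diol, and the α-carbon of the aldehyde is quaternary and cannot epimerise.

Step 16
Reactants: 22 (2S)-4-[(1S,2S,3S,6R)-3-bromo-6-hydroxy-2,6-dimethyl-2-(4-methylpent-3-en-1-yl)cyclohexyl]-2-hydroxy-2-methylbutanal
Product: 23 (1R,2S,3S,4S)-4-bromo-2-[(3S)-3-hydroxy-3-methylpent-4-en-1-yl]-1,3-dimethyl-3-(4-methylpent-3-en-1-yl)cyclohexan-1-ol
Conditions: Ph3PCH3Br, KOtBu (3.5 equiv of ylide), THF, 0 °C; then 22, 0 °C to rt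
Reagents that add atoms: methyltriphenylphosphonium bromide, C[P+](c1ccccc1)(c1ccccc1)c1ccccc1.[Br-]
Why: Wittig methylenation of an α-hydroxy aldehyde with excess ylide to cover the two hydroxyl groups; C9 keeps the (S) configuration brought in from 9, and the final conditions are basic, which the tertiary allylic alcohol tolerates.

## Compound list

1 | 2-(2-bromoethyl)-1,3-dioxolane | BrCCC1OCCO1 | starting material
2 | [2-(1,3-dioxolan-2-yl)ethyl]magnesium bromide | Br[Mg]CCC1OCCO1 | intermediate
3 | bis[2-(1,3-dioxolan-2-yl)ethyl]zinc | C1COC(O1)CC[Zn]CCC1OCCO1 | intermediate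
4 | 2-methylcyclohex-2-en-1-one | CC1=CCCCC1=O | starting material
5 | (1S)-1-[2-(1,3-dioxolan-2-yl)ethyl]-2-methylcyclohex-2-en-1-ol | CC1=CCCC[C@]1(O)CCC2OCCO2 | intermediate
6 | (2S,3S)-3-bromo-2-[2-(1,3-dioxolan-2-yl)ethyl]-2-methylcyclohexan-1-one | O=C1[C@](C)(CCC2OCCO2)[C@@H](Br)CCC1 | intermediate
7 | potassium (5S,6S)-5-bromo-6-[2-(1,3-dioxolan-2-yl)ethyl]-6-methylcyclohex-1-en-1-olate | [K+].[O-]C1=CCC[C@H](Br)[C@@]1(C)CCC2OCCO2 | intermediate
8 | (5S,6S)-5-bromo-6-[2-(1,3-dioxolan-2-yl)ethyl]-6-methylcyclohex-1-en-1-yl trifluoromethanesulfonate | FC(F)(F)S(=O)(=O)OC1=CCC[C@H](Br)[C@@]1(C)CCC2OCCO2 | intermediate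
9 | (2S)-2-hydroxy-2-methylbutanedioic acid ((S)-citramalic acid) | C[C@](O)(CC(=O)O)C(=O)O | starting material
10 | (2S)-2-methylbutane-1,2,4-triol | C[C@](O)(CCO)CO | intermediate
11 | 2-[(4S)-2,2,4-trimethyl-1,3-dioxolan-4-yl]ethan-1-ol | OCC[C@@]1(C)COC(C)(C)O1 | intermediate
12 | (4S)-4-(2-iodoethyl)-2,2,4-trimethyl-1,3-dioxolane | ICC[C@@]1(C)COC(C)(C)O1 | intermediate
13 | {2-[(4S)-2,2,4-trimethyl-1,3-dioxolan-4-yl]ethyl}zinc iodide | I[Zn]CC[C@@]1(C)COC(C)(C)O1 | intermediate
14 | (4S)-4-(2-{(5S,6S)-5-bromo-6-[2-(1,3-dioxolan-2-yl)ethyl]-6-methylcyclohex-1-en-1-yl}ethyl)-2,2,4-trimethyl-1,3-dioxolane | C1(CC[C@@]2(C)COC(C)(C)O2)=CCC[C@H](Br)[C@@]1(C)CCC3OCCO3 | intermediate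
15 | monoalkylborane corresponding to 16 (BH2 on C6 in place of the hydroxyl group, same arrangement at every centre) | C1OC(C)(C)O[C@@]1(C)CC[C@H]1[C@](C)(CCC2OCCO2)[C@@H](Br)CC[C@@H]1B | intermediate
16 | (1S,2S,3S,4S)-4-bromo-3-[2-(1,3-dioxolan-2-yl)ethyl]-3-methyl-2-{2-[(4S)-2,2,4-trimethyl-1,3-dioxolan-4-yl]ethyl}cyclohexan-1-ol | C1OC(C)(C)O[C@@]1(C)CC[C@H]1[C@](C)(CCC2OCCO2)[C@@H](Br)CC[C@@H]1O | intermediate
17 | (2S,3S,4S)-4-bromo-3-[2-(1,3-dioxolan-2-yl)ethyl]-3-methyl-2-{2-[(4S)-2,2,4-trimethyl-1,3-dioxolan-4-yl]ethyl}cyclohexan-1-one | C1OC(C)(C)O[C@@]1(C)CC[C@H]1[C@](C)(CCC2OCCO2)[C@@H](Br)CCC1=O | intermediate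
18 | (1R,2S,3S,4S)-4-bromo-3-[2-(1,3-dioxolan-2-yl)ethyl]-1,3-dimethyl-2-{2-[(4S)-2,2,4-trimethyl-1,3-dioxolan-4-yl]ethyl}cyclohexan-1-ol | C1OC(C)(C)O[C@@]1(C)CC[C@H]1[C@](C)(CCC2OCCO2)[C@@H](Br)CC[C@@]1(C)O | intermediate
19 | 3-[(1S,2S,3R,6S)-6-bromo-3-hydroxy-1,3-dimethyl-2-{2-[(4S)-2,2,4-trimethyl-1,3-dioxolan-4-yl]ethyl}cyclohexyl]propanal | C1OC(C)(C)O[C@@]1(C)CC[C@H]1[C@](C)(CCC=O)[C@@H](Br)CC[C@@]1(C)O | intermediate
20 | (1R,2S,3S,4S)-4-bromo-1,3-dimethyl-3-(4-methylpent-3-en-1-yl)-2-{2-[(4S)-2,2,4-trimethyl-1,3-dioxolan-4-yl]ethyl}cyclohexan-1-ol | C1OC(C)(C)O[C@@]1(C)CC[C@H]1[C@](C)(CCC=C(C)C)[C@@H](Br)CC[C@@]1(C)O | intermediate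
21 | (2S)-4-[(1S,2S,3S,6R)-3-bromo-6-hydroxy-2,6-dimethyl-2-(4-methylpent-3-en-1-yl)cyclohexyl]-2-methylbutane-1,2-diol | OC[C@@](C)(O)CC[C@H]1[C@](C)(CCC=C(C)C)[C@@H](Br)CC[C@@]1(C)O | intermediate
22 | (2S)-4-[(1S,2S,3S,6R)-3-bromo-6-hydroxy-2,6-dimethyl-2-(4-methylpent-3-en-1-yl)cyclohexyl]-2-hydroxy-2-methylbutanal | O=C[C@@](C)(O)CC[C@H]1[C@](C)(CCC=C(C)C)[C@@H](Br)CC[C@@]1(C)O | intermediate
23 | (1R,2S,3S,4S)-4-bromo-2-[(3S)-3-hydroxy-3-methylpent-4-en-1-yl]-1,3-dimethyl-3-(4-methylpent-3-en-1-yl)cyclohexan-1-ol | C=C[C@@](C)(O)CC[C@H]1[C@](C)(CCC=C(C)C)[C@@H](Br)CC[C@@]1(C)O | target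

## Step count and least certain steps

Total: 16 steps. Longest linear sequence: 13 steps (steps 1–4 and 8–16, from 1); the branch from 9 (steps 5–7) joins at step 8.

**Step 3 (key step).** Bromination may occur on the chain face, after which the anti hydroxyl closes a bromo epoxide. The C1–C6 ring bond may migrate instead of the chain, giving ring contraction. An acetal oxygen may intercept the bromonium ion, or HBr may open the acetal. All of these depend on the free hydroxyl directing the reagent and on the chain staying pseudoaxial. Fallback, from 5 back to 6: 5 is silylated (N-(trimethylsilyl)imidazole) to (1S)-trimethylsilyl ether F1, and F1 is treated with the same bromine donor in MeCN at −20 °C. The shift is then ended by loss of silicon, not of a proton. With no O–H there is no hypobromite and no epoxide closure, and face selection rests on shielding by the pseudoaxial chain alone.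

**Step 2.** The acetal oxygens of 3 may bind titanium or zinc and slow the catalytic cycle, and residual magnesium salts may open an uncatalysed racemic addition; both erode enantioselectivity. Fallback, from 4 back to 5: Grignard reagent 2 is added to 4 in the presence of CeCl3 to give racemic alcohol F2. F2 is resolved by preparative chromatography on a chiral stationary phase, which returns 5 and leaves the (1R)-antipode F3 to be discarded. This costs half the material but is independent of the catalyst.

**Step 9.** Poor facial selectivity is the main concern: in the alternative half-chair the C2 chain is pseudoaxial and the borane can approach from the methyl face, giving the C1 epimer. Slow reaction of the hindered alkene is a second concern. Fallback, from 14 back to 17: the hydroboration mixture of 16 and C1-epimeric alcohol F4 is oxidised as in step 10 to 17 and C1-epimeric ketone F5. Brief exposure to DBU in CH2Cl2 equilibrates C1 toward 17, whose side chain is equatorial; control thus moves from kinetic face selection to thermodynamic preference. That preference is expected to be modest, and the base must be kept mild because a C1 enolate can displace the C3 bromide.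

**Step 8.** Transmetallation and reductive elimination at the alkenylpalladium next to the quaternary carbon may be slow, so that β-hydride elimination from the alkyl group competes. Zinc dust carried over could insert into the C–Br bond. Fallback, from 12 and 8 back to 14: 12 is dehydroiodinated with KOtBu to (4S)-4-ethenyl-2,2,4-trimethyl-1,3-dioxolane F6. F6 is hydroborated with 9-borabicyclo[3.3.1]nonane to the B-alkyl borane F7, and F7 is coupled with 8 in a Suzuki–Miyaura reaction (PdCl2(dppf), aq K3PO4, DMF/THF, 50 °C).

**Step 16.** Under the basic ylide the free α-hydroxy aldehyde may undergo α-ketol rearrangement or self-condensation faster than olefination, and alkoxide aggregates may stall conversion. Fallback, from 21 back to 23, bypassing 22: selective sulfonylation of the primary hydroxyl (TsCl, Et3N, cat. DMAP) gives primary tosylate F8, and K2CO3 in MeOH closes it to (2S)-epoxide F9. Excess dimethylsulfonium methylide then opens F9 at its CH2, and the resulting β-alkoxy sulfonium eliminates to the vinyl carbinol of 23.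

## Further compounds

F1 | step 3 | (1S)-1-[2-(1,3-dioxolan-2-yl)ethyl]-2-methyl-1-(trimethylsilyloxy)cyclohex-2-ene | CC1=CCCC[C@]1(O[Si](C)(C)C)CCC2OCCO2
F2 | step 2 | racemic 1-[2-(1,3-dioxolan-2-yl)ethyl]-2-methylcyclohex-2-en-1-ol | CC1=CCCCC1(O)CCC2OCCO2
F3 | step 2 | (1R)-1-[2-(1,3-dioxolan-2-yl)ethyl]-2-methylcyclohex-2-en-1-ol | CC1=CCCC[C@@]1(O)CCC2OCCO2
F4 | step 9 | (1R,2R,3S,4S)-4-bromo-3-[2-(1,3-dioxolan-2-yl)ethyl]-3-methyl-2-{2-[(4S)-2,2,4-trimethyl-1,3-dioxolan-4-yl]ethyl}cyclohexan-1-ol | C1OC(C)(C)O[C@@]1(C)CC[C@@H]1[C@](C)(CCC2OCCO2)[C@@H](Br)CC[C@H]1O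
F5 | step 9 | (2R,3S,4S)-4-bromo-3-[2-(1,3-dioxolan-2-yl)ethyl]-3-methyl-2-{2-[(4S)-2,2,4-trimethyl-1,3-dioxolan-4-yl]ethyl}cyclohexan-1-one | C1OC(C)(C)O[C@@]1(C)CC[C@@H]1[C@](C)(CCC2OCCO2)[C@@H](Br)CCC1=O
F6 | step 8 | (4S)-4-ethenyl-2,2,4-trimethyl-1,3-dioxolane | C=C[C@@]1(C)COC(C)(C)O1
F7 | step 8 | 9-{2-[(4S)-2,2,4-trimethyl-1,3-dioxolan-4-yl]ethyl}-9-borabicyclo[3.3.1]nonane | C1CC2CCCC(C1)B2CC[C@@]3(C)COC(C)(C)O3
F8 | step 16 | (2S)-4-[(1S,2S,3S,6R)-3-bromo-6-hydroxy-2,6-dimethyl-2-(4-methylpent-3-en-1-yl)cyclohexyl]-2-hydroxy-2-methylbutyl 4-methylbenzenesulfonate | Cc1ccc(cc1)S(=O)(=O)OC[C@@](C)(O)CC[C@H]1[C@](C)(CCC=C(C)C)[C@@H](Br)CC[C@@]1(C)O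
F9 | step 16 | (1R,2S,3S,4S)-4-bromo-1,3-dimethyl-3-(4-methylpent-3-en-1-yl)-2-{2-[(2S)-2-methyloxiran-2-yl]ethyl}cyclohexan-1-ol | C1O[C@@]1(C)CC[C@H]1[C@](C)(CCC=C(C)C)[C@@H](Br)CC[C@@]1(C)O
A1 | alternative 1 | (3S)-3,7-dimethyl-3-(nitromethyl)oct-6-enal | O=CC[C@](C)(CCC=C(C)C)C[N+](=O)[O-]
A2 | alternative 1 | but-3-en-2-one | CC(=O)C=C
A3 | alternative 1 | 2-hydroxy-2,6-dimethyl-6-(4-methylpent-3-enyl)-5-nitrocyclohexane-1-carbaldehyde, configuration as in the SMILES | O=C[C@H]1[C@](C)(CCC=C(C)C)[C@@H]([N+](=O)[O-])CC[C@@]1(C)O
A4 | alternative 2 | (4R)-4-hydroxy-2,4-dimethylcyclohex-2-en-1-one | CC1=C[C@](C)(O)CCC1=O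
A5 | alternative 2 | [2-(2-methyl-1,3-dioxolan-2-yl)ethyl]magnesium bromide | CC1(CC[Mg]Br)OCCO1
A6 | alternative 2 | 5-iodo-2-methylpent-2-ene | CC(C)=CCCI
A7 | alternative 2 | 4-hydroxy-2,4-dimethyl-2-(4-methylpent-3-enyl)-3-[2-(2-methyl-1,3-dioxolan-2-yl)ethyl]cyclohexan-1-one, configuration as in the SMILES | CC1(CC[C@H]2[C@](C)(CCC=C(C)C)C(=O)CC[C@@]2(C)O)OCCO1
A8 | alternative 3 | (1E)-2,6-dimethyl-1-nitrohepta-1,5-diene | CC(C)=CCC/C(C)=C/[N+](=O)[O-]
A9 | alternative 3 | (3S,6Z)-3-methyl-3-(triethylsilyloxy)-7-(trimethylsilyloxy)nona-1,6,8-triene | C=C[C@@](C)(O[Si](CC)(CC)CC)CC/C=C(\O[Si](C)(C)C)C=C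
A10 | alternative 3 | 3-methyl-3-(4-methylpent-3-enyl)-2-[(S)-3-methyl-3-(triethylsilyloxy)pent-4-enyl]-4-nitrocyclohexan-1-one, configuration as in the SMILES | C=C[C@@](C)(O[Si](CC)(CC)CC)CC[C@H]1[C@](C)(CCC=C(C)C)[C@@H]([N+](=O)[O-])CCC1=O
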